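**Target.** (6S,3'R,6'S)-3'-Hydroxy-ε,ε-caroten-3-one (23). Read from the SMILES: both ring carbons that carry the polyene are S, the carbinol carbon is R, and the 3'-OH is cis to the C6' chain.

**Assumption.** Crocetin dialdehyde (the C20 dial 18), both Grignard solutions and tributyl(iodomethyl)stannane are taken as purchasable; a crude intermediate carried on without purification is counted inside the same step.

## Retrosynthetic overview

1. 23 ⇐ diol 22 (MnO2 on one of two equivalent allylic OH) ⇐ 21 ⇐ double Julia–Kocienski olefination of 2 × C10 sulfone 17 with C20 dial 18 (makes C7=C8 and C7'=C8').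
2. 17 ⇐ alcohol 15 ⇐ key step: [2,3]-Wittig–Still rearrangement of 13, which makes the C6–C7 bond, sets C6 (S) by 1,3-chirality transfer from the C4 oxygen, and moves the double bond into the ε position.
3. 13 ⇐ cis-alcohol 11 ⇐ enone 10 (hydride anti to the C3 silyloxy group) ⇐ SeO2 allylic oxidation of cyclohexene 8.
4. Rings: only one ring is built, the trimethylcyclohexene 8, by ring-closing metathesis of diene 7; it is made once and becomes both end rings.
5. 7 ⇐ (S)-epichlorohydrin 1, opened in turn by isopropenyl and (γ-attack) prenyl Grignard reagents; its carbinol carbon becomes C3/C3' and is the only purchased stereocentre.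

## Route

Step 1
Reactants: 1 (S)-epichlorohydrin; 2 isopropenylmagnesium bromide
Product: 3 (S)-1-chloro-4-methylpent-4-en-2-ol
Conditions: 2 (1.3 equiv), CuI (5 mol%), THF, −40 → −20 °C; NH4Cl aq.
Reagents that add atoms: none
Why: Copper-catalysed Grignard opening of the epoxide at its terminal CH2 (SN2) leaves the C–Cl bond and the carbinol stereocentre untouched, so the future C3/C3' centre is carried over from the chiral pool.

Step 2
Reactants: 3 (S)-1-chloro-4-methylpent-4-en-2-ol; 4 prenylmagnesium chloride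
Product: 6 (S)-2,6,6-trimethylocta-1,7-dien-4-ol, via (S)-2-(2-methylallyl)oxirane 5 (not isolated)
Conditions: powdered KOH, Et2O, 0 → 20 °C, filter, dry (MgSO4); then 4 (1.5 equiv), THF, −30 → 0 °C, no copper salt; NH4Cl aq.
Reagents that add atoms: none
Why: Intramolecular Williamson closure gives the terminal epoxide without touching the stereocentre, and the copper-free allylic Grignard reagent opens it at CH2 through its γ-carbon (SE2' mode), building the gem-dimethyl carbon C1 together with the vinyl group needed for ring closure.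

Step 3
Reactants: 6 (S)-2,6,6-trimethylocta-1,7-dien-4-ol
Product: 7 (S)-tert-butyl[(2,6,6-trimethylocta-1,7-dien-4-yl)oxy]diphenylsilane
Conditions: TBDPSCl (1.2 equiv), imidazole (2.5 equiv), DMF, 20 °C
Reagents that add atoms: tert-butyl(chloro)diphenylsilane, CC(C)(C)[Si](Cl)(c1ccccc1)c1ccccc1
Why: Standard silylation of a secondary alcohol, with TBDPS chosen because it resists 1,2-silyl migration in the alkoxide of step 7 and survives every later step up to fluoride cleavage.

Step 4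
Reactants: 7 (S)-tert-butyl[(2,6,6-trimethylocta-1,7-dien-4-yl)oxy]diphenylsilane
Product: 8 (S)-tert-butyldiphenyl[(3,5,5-trimethylcyclohex-3-en-1-yl)oxy]silane
Conditions: second-generation Grubbs catalyst RuCl2(=CHPh)(PCy3)(H2IMes) (5 mol%), toluene (0.01 M), 80 °C, argon sparge
Reagents that add atoms: none
Why: Ring-closing olefin metathesis of a 1,7-diene to a six-membered trisubstituted cycloalkene, driven by loss of ethene and helped by the gem-dimethyl (Thorpe–Ingold) effect, with no stereocentre involved.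

Step 5
Reactants: 8 (S)-tert-butyldiphenyl[(3,5,5-trimethylcyclohex-3-en-1-yl)oxy]silane
Product: 10 (R)-6-[(tert-butyldiphenylsilyl)oxy]-2,4,4-trimethylcyclohex-2-en-1-one, via C1-epimeric allylic alcohol 9 (not isolated)
Conditions: SeO2 (20 mol%), t-BuOOH (3 equiv), CH2Cl2, 20 °C; Na2S2O3 wash; crude + Dess–Martin periodinane (1.5 equiv), NaHCO3, CH2Cl2, 20 °C
Reagents that add atoms: tert-butyl hydroperoxide, CC(C)(C)OO
Why: The Sharpless SeO2 allylic oxidation (ene reaction, then [2,3]-sigmatropic shift of the allylseleninic acid) oxygenates the one ring CH2 attached to the methyl-bearing alkene carbon without moving the double bond, and the Dess–Martin oxidation converges both carbinol epimers to one enone while the silyloxy stereocentre stays out of both events.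

Step 6
Reactants: 10 (R)-6-[(tert-butyldiphenylsilyl)oxy]-2,4,4-trimethylcyclohex-2-en-1-one
Product: 11 (1S,6R)-6-[(tert-butyldiphenylsilyl)oxy]-2,4,4-trimethylcyclohex-2-en-1-ol
Conditions: LiBH(s-Bu)3 (L-Selectride, 1.2 equiv), THF, −78 °C; NH4Cl aq.
Reagents that add atoms: none
Why: 1,2-Reduction by the bulky hydride from the face anti to the neighbouring silyloxy group (conjugate addition is blocked by the neopentyl β-carbon) gives the cis-alcohol, so this temporary carbinol centre is set by the purchased one (substrate control).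

Step 7
Reactants: 11 (1S,6R)-6-[(tert-butyldiphenylsilyl)oxy]-2,4,4-trimethylcyclohex-2-en-1-ol; 12 tributyl(iodomethyl)stannane
Product: 13 tributyl({[(1S,6R)-6-[(tert-butyldiphenylsilyl)oxy]-2,4,4-trimethylcyclohex-2-en-1-yl]oxy}methyl)stannane
Conditions: KH (1.5 equiv), 18-crown-6 (cat.), THF, 0 °C; then 12 (1.3 equiv), 0 → 20 °C
Reagents that add atoms: none
Why: Williamson etherification of the potassium alkoxide with the iodomethylstannane gives the Still precursor without change at any stereocentre.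

Step 8
Reactants: 13 tributyl({[(1S,6R)-6-[(tert-butyldiphenylsilyl)oxy]-2,4,4-trimethylcyclohex-2-en-1-yl]oxy}methyl)stannane
Product: 15 [(1S,4R)-4-[(tert-butyldiphenylsilyl)oxy]-2,6,6-trimethylcyclohex-2-en-1-yl]methanol, via lithiomethyl ether 14 (not isolated)
Conditions: n-BuLi (1.5 equiv), THF, −78 °C, 1 h; NH4Cl aq.
Reagents that add atoms: none
Why: Tin–lithium exchange gives an α-alkoxymethyllithium that undergoes the [2,3]-Wittig–Still sigmatropic rearrangement through a five-membered envelope transition state, forming the C6–C7 bond suprafacially on the face that carried the allylic oxygen (cis to the silyloxy group), which sets C6 as S and moves the double bond to C4=C5.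

Step 9
Reactants: 15 [(1S,4R)-4-[(tert-butyldiphenylsilyl)oxy]-2,6,6-trimethylcyclohex-2-en-1-yl]methanol
Product: 16 5-({[(1S,4R)-4-[(tert-butyldiphenylsilyl)oxy]-2,6,6-trimethylcyclohex-2-en-1-yl]methyl}sulfanyl)-1-phenyl-1H-tetrazole
Conditions: 1-phenyl-1H-tetrazole-5-thiol (1.5 equiv), PPh3 (1.5 equiv), DIAD (1.5 equiv), THF, 0 → 20 °C
Reagents that add atoms: 1-phenyl-1H-tetrazole-5-thiol, Sc1nnnn1-c1ccccc1
Why: Mitsunobu thioetherification of the primary alcohol is an SN2 reaction at CH2 and involves no stereocentre.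

Step 10
Reactants: 16 5-({[(1S,4R)-4-[(tert-butyldiphenylsilyl)oxy]-2,6,6-trimethylcyclohex-2-en-1-yl]methyl}sulfanyl)-1-phenyl-1H-tetrazole
Product: 17 5-({[(1S,4R)-4-[(tert-butyldiphenylsilyl)oxy]-2,6,6-trimethylcyclohex-2-en-1-yl]methyl}sulfonyl)-1-phenyl-1H-tetrazole
Conditions: (NH4)6Mo7O24·4H2O (0.2 equiv), 30% H2O2 (10 equiv), EtOH, 0 → 20 °C
Reagents that add atoms: hydrogen peroxide, OO
Why: Molybdate-catalysed peroxide oxidation takes the sulfide to the sulfone and is chemoselective over the trisubstituted ring alkene and the silyl ether.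

Step 11
Reactants: 17 5-({[(1S,4R)-4-[(tert-butyldiphenylsilyl)oxy]-2,6,6-trimethylcyclohex-2-en-1-yl]methyl}sulfonyl)-1-phenyl-1H-tetrazole (2.4 equiv); 18 crocetin dialdehyde
Product: 21 (3R,6S,3'R,6'S)-3,3'-bis[(tert-butyldiphenylsilyl)oxy]-ε,ε-carotene, via potassium sulfonyl carbanion 19 (not isolated), via C30 apo-aldehyde 20 (not isolated)
Conditions: KN(SiMe3)2 (2.5 equiv), DME, −78 °C, 30 min; then 18 (1.0 equiv) in THF, −78 → 20 °C, dark; then I2 (1 mol%), CH2Cl2, daylight, 20 min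
Reagents that add atoms: none
Why: The double Julia–Kocienski olefination (addition, Smiles rearrangement, loss of SO2 and tetrazololate) joins two C10 end groups to the C20 dial with E-selective formation of C7=C8 and C7'=C8', deprotonation occurs only next to sulfur so C6 is not epimerised, and the iodine equilibration converts residual 7Z material to the all-E polyene.

Step 12
Reactants: 21 (3R,6S,3'R,6'S)-3,3'-bis[(tert-butyldiphenylsilyl)oxy]-ε,ε-carotene
Product: 22 (3R,6S,3'R,6'S)-ε,ε-carotene-3,3'-diol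
Conditions: Bu4NF (4 equiv), THF, 20 °C, dark, argon
Reagents that add atoms: none
Why: Fluoride-induced Si–O cleavage frees both allylic alcohols under conditions that leave the polyene and all four stereocentres untouched.

Step 13
Reactants: 22 (3R,6S,3'R,6'S)-ε,ε-carotene-3,3'-diol
Product: 23 (6S,3'R,6'S)-3'-hydroxy-ε,ε-caroten-3-one
Conditions: activated MnO2 (added in portions), CH2Cl2/acetone, 20 °C, dark, stopped at about one third conversion of the hydroxyl groups; chromatography on deactivated silica, recovered 22 recycled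
Reagents that add atoms: none
Why: MnO2 oxidises only allylic alcohols under neutral conditions (no base, so the γ-stereocentre C6 of the new enone is not epimerised), and since the two hydroxyls of the C2-symmetric diol are equivalent, partial conversion gives a single mono-ketone (about 40–45% per pass) that is easily separated from recovered diol and from the dione.

## Compound list

1 | (S)-epichlorohydrin | ClC[C@@H]1CO1 | starting material
2 | isopropenylmagnesium bromide | C=C(C)[Mg]Br | starting material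
3 | (S)-1-chloro-4-methylpent-4-en-2-ol | ClC[C@@H](O)CC(C)=C | intermediate
4 | prenylmagnesium chloride (3-methylbut-2-en-1-ylmagnesium chloride) | CC(C)=CC[Mg]Cl | starting material
5 | (S)-2-(2-methylallyl)oxirane | C=C(C)C[C@H]1CO1 | intermediate
6 | (S)-2,6,6-trimethylocta-1,7-dien-4-ol | C=C(C)C[C@H](O)CC(C)(C)C=C | intermediate
7 | (S)-tert-butyl[(2,6,6-trimethylocta-1,7-dien-4-yl)oxy]diphenylsilane | C=C(C)C[C@H](O[Si](c1ccccc1)(c1ccccc1)C(C)(C)C)CC(C)(C)C=C | intermediate
8 | (S)-tert-butyldiphenyl[(3,5,5-trimethylcyclohex-3-en-1-yl)oxy]silane | CC1=CC(C)(C)C[C@@H](O[Si](c2ccccc2)(c2ccccc2)C(C)(C)C)C1 | intermediate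
9 | (6R)-6-[(tert-butyldiphenylsilyl)oxy]-2,4,4-trimethylcyclohex-2-en-1-ol, both C1 epimers | CC1=CC(C)(C)C[C@@H](O[Si](c2ccccc2)(c2ccccc2)C(C)(C)C)C1O | intermediate
10 | (R)-6-[(tert-butyldiphenylsilyl)oxy]-2,4,4-trimethylcyclohex-2-en-1-one | CC1=CC(C)(C)C[C@@H](O[Si](c2ccccc2)(c2ccccc2)C(C)(C)C)C1=O | intermediate
11 | (1S,6R)-6-[(tert-butyldiphenylsilyl)oxy]-2,4,4-trimethylcyclohex-2-en-1-ol (OH cis to OSi) | CC1=CC(C)(C)C[C@@H](O[Si](c2ccccc2)(c2ccccc2)C(C)(C)C)[C@H]1O | intermediate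
12 | tributyl(iodomethyl)stannane | CCCC[Sn](CCCC)(CCCC)CI | starting material
13 | tributyl({[(1S,6R)-6-[(tert-butyldiphenylsilyl)oxy]-2,4,4-trimethylcyclohex-2-en-1-yl]oxy}methyl)stannane | CC1=CC(C)(C)C[C@@H](O[Si](c2ccccc2)(c2ccccc2)C(C)(C)C)[C@H]1OC[Sn](CCCC)(CCCC)CCCC | intermediate
14 | ({[(1S,6R)-6-[(tert-butyldiphenylsilyl)oxy]-2,4,4-trimethylcyclohex-2-en-1-yl]oxy}methyl)lithium | CC1=CC(C)(C)C[C@@H](O[Si](c2ccccc2)(c2ccccc2)C(C)(C)C)[C@H]1OC[Li] | intermediate
15 | [(1S,4R)-4-[(tert-butyldiphenylsilyl)oxy]-2,6,6-trimethylcyclohex-2-en-1-yl]methanol (CH2OH cis to OSi) | OC[C@@H]1C(C)=C[C@H](O[Si](c2ccccc2)(c2ccccc2)C(C)(C)C)CC1(C)C | intermediate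
16 | 5-({[(1S,4R)-4-[(tert-butyldiphenylsilyl)oxy]-2,6,6-trimethylcyclohex-2-en-1-yl]methyl}sulfanyl)-1-phenyl-1H-tetrazole | C(Sc1nnnn1-c1ccccc1)[C@@H]1C(C)=C[C@H](O[Si](c2ccccc2)(c2ccccc2)C(C)(C)C)CC1(C)C | intermediate
17 | 5-({[(1S,4R)-4-[(tert-butyldiphenylsilyl)oxy]-2,6,6-trimethylcyclohex-2-en-1-yl]methyl}sulfonyl)-1-phenyl-1H-tetrazole | O=S(=O)(C[C@@H]1C(C)=C[C@H](O[Si](c2ccccc2)(c2ccccc2)C(C)(C)C)CC1(C)C)c1nnnn1-c1ccccc1 | intermediate
18 | crocetin dialdehyde, (all-E)-2,6,11,15-tetramethylhexadeca-2,4,6,8,10,12,14-heptaenedial | O=C/C(C)=C/C=C/C(C)=C/C=C/C=C(C)/C=C/C=C(C)/C=O | starting material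
19 | potassium salt of 17 metalated at the CH2 next to sulfur | [K+].O=S(=O)([CH-][C@@H]1C(C)=C[C@H](O[Si](c2ccccc2)(c2ccccc2)C(C)(C)C)CC1(C)C)c1nnnn1-c1ccccc1 | intermediate
20 | (3R,6S)-3-[(tert-butyldiphenylsilyl)oxy]-8'-apo-ε-caroten-8'-al | O=C/C(C)=C/C=C/C(C)=C/C=C/C=C(C)/C=C/C=C(C)/C=C/[C@@H]1C(C)=C[C@H](O[Si](c2ccccc2)(c2ccccc2)C(C)(C)C)CC1(C)C | intermediate
21 | (3R,6S,3'R,6'S)-3,3'-bis[(tert-butyldiphenylsilyl)oxy]-ε,ε-carotene | CC1=C[C@H](O[Si](c2ccccc2)(c2ccccc2)C(C)(C)C)CC(C)(C)[C@@H]1/C=C/C(C)=C/C=C/C(C)=C/C=C/C=C(C)/C=C/C=C(C)/C=C/[C@@H]1C(C)=C[C@H](O[Si](c2ccccc2)(c2ccccc2)C(C)(C)C)CC1(C)C | intermediate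
22 | (3R,6S,3'R,6'S)-ε,ε-carotene-3,3'-diol | CC1=C[C@H](O)CC(C)(C)[C@@H]1/C=C/C(C)=C/C=C/C(C)=C/C=C/C=C(C)/C=C/C=C(C)/C=C/[C@@H]1C(C)=C[C@H](O)CC1(C)C | intermediate
23 | (6S,3'R,6'S)-3'-hydroxy-ε,ε-caroten-3-one | CC1=CC(=O)CC(C)(C)[C@@H]1/C=C/C(C)=C/C=C/C(C)=C/C=C/C=C(C)/C=C/C=C(C)/C=C/[C@@H]1C(C)=C[C@H](O)CC1(C)C | target

## Summary

Total step count: 13. Longest linear sequence: 13 steps (1 → 23; sulfone 17 is used twice in step 11).

**Steps most likely to fail, with fallbacks**

Step 5 (SeO2 oxidation of a ring CH2 flanked by a bulky silyloxy carbon; the ene step must reach the alkene carbon next to the quaternary centre, and methyl oxidation may compete). Fallback: bring the oxygen in with the chiral-pool piece instead of by C–H oxidation. It sets out from 4 and comes back at 9. Purchased (R)-glycidyl trityl ether (C(OC[C@H]1CO1)(c1ccccc1)(c1ccccc1)c1ccccc1) is opened by 4 without copper to (R)-4,4-dimethyl-1-(trityloxy)hex-5-en-2-ol F1. Silylation (TBDPSCl, imidazole) gives (R)-tert-butyl{[4,4-dimethyl-1-(trityloxy)hex-5-en-2-yl]oxy}diphenylsilane F2. Detritylation (TsOH, MeOH/CH2Cl2, 0 °C) gives (R)-2-[(tert-butyldiphenylsilyl)oxy]-4,4-dimethylhex-5-en-1-ol F3, and Dess–Martin oxidation gives (R)-2-[(tert-butyldiphenylsilyl)oxy]-4,4-dimethylhex-5-enal F4. Addition of 2 at −78 °C gives (4R)-4-[(tert-butyldiphenylsilyl)oxy]-2,6,6-trimethylocta-1,7-dien-3-ol F5 (Felkin-type, anti epimer expected as the major one). Ring-closing metathesis under the step 4 conditions then gives 9, which is oxidised to 10 as in the second stage of step 5.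

Step 8 (the key rearrangement has to form a bond at a neopentyl-type carbon, and the alkoxide of step 7 could still suffer silyl migration). Fallback: a neutral, carbene-based [2,3] shift that needs neither an alkoxide nor an organolithium. It sets out from 11 and comes back at 15. Heating 11 with N,N-dimethylformamide dimethyl acetal in xylene at 150–160 °C (Büchi rearrangement of the alkoxy(amino)carbene, same suprafacial sense) gives (1S,4R)-4-[(tert-butyldiphenylsilyl)oxy]-N,N,2,6,6-pentamethylcyclohex-2-ene-1-carboxamide F6. Reduction with LiNH2BH3 (THF, 0 → 20 °C) gives alcohol 15.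

Step 13 (no chemoselectivity between the two equivalent hydroxyls; yield is capped near 45% per pass and over-oxidation gives the dione). Fallback: differentiate the ends before coupling. It sets out from 17 and comes back at 23. Part of 17 is desilylated (Bu4NF, THF) to (1R,4S)-3,5,5-trimethyl-4-{[(1-phenyl-1H-tetrazol-5-yl)sulfonyl]methyl}cyclohex-2-en-1-ol F7. Separately, 17 (1 equiv, KN(SiMe3)2) is coupled with an excess of 18 (3 equiv) and the mono-olefination product 20 is isolated this time. The dianion of F7 (2.1 equiv KN(SiMe3)2) is then coupled with 20 to give (3R,6S,3'R,6'S)-3'-[(tert-butyldiphenylsilyl)oxy]-ε,ε-caroten-3-ol F8. MnO2 oxidises its single free allylic alcohol to (6S,3'R,6'S)-3'-[(tert-butyldiphenylsilyl)oxy]-ε,ε-caroten-3-one F9. HF·pyridine buffered with pyridine (THF, 0 °C, non-basic so C6 is safe) then gives 23.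

## Further compounds

F1 | step 5 | (R)-4,4-dimethyl-1-(trityloxy)hex-5-en-2-ol | C=CC(C)(C)C[C@@H](O)COC(c1ccccc1)(c1ccccc1)c1ccccc1
F2 | step 5 | (R)-tert-butyl{[4,4-dimethyl-1-(trityloxy)hex-5-en-2-yl]oxy}diphenylsilane | C=CC(C)(C)C[C@@H](O[Si](c1ccccc1)(c1ccccc1)C(C)(C)C)COC(c1ccccc1)(c1ccccc1)c1ccccc1
F3 | step 5 | (R)-2-[(tert-butyldiphenylsilyl)oxy]-4,4-dimethylhex-5-en-1-ol | C=CC(C)(C)C[C@@H](O[Si](c1ccccc1)(c1ccccc1)C(C)(C)C)CO
F4 | step 5 | (R)-2-[(tert-butyldiphenylsilyl)oxy]-4,4-dimethylhex-5-enal | C=CC(C)(C)C[C@@H](O[Si](c1ccccc1)(c1ccccc1)C(C)(C)C)C=O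
F5 | step 5 | (4R)-4-[(tert-butyldiphenylsilyl)oxy]-2,6,6-trimethylocta-1,7-dien-3-ol, both C3 epimers | C=CC(C)(C)C[C@@H](O[Si](c1ccccc1)(c1ccccc1)C(C)(C)C)C(O)C(C)=C
F6 | step 8 | (1S,4R)-4-[(tert-butyldiphenylsilyl)oxy]-N,N,2,6,6-pentamethylcyclohex-2-ene-1-carboxamide | CN(C)C(=O)[C@@H]1C(C)=C[C@H](O[Si](c2ccccc2)(c2ccccc2)C(C)(C)C)CC1(C)C
F7 | step 13 | (1R,4S)-3,5,5-trimethyl-4-{[(1-phenyl-1H-tetrazol-5-yl)sulfonyl]methyl}cyclohex-2-en-1-ol | O=S(=O)(C[C@@H]1C(C)=C[C@H](O)CC1(C)C)c1nnnn1-c1ccccc1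
F8 | step 13 | (3R,6S,3'R,6'S)-3'-[(tert-butyldiphenylsilyl)oxy]-ε,ε-caroten-3-ol | CC1=C[C@H](O)CC(C)(C)[C@@H]1/C=C/C(C)=C/C=C/C(C)=C/C=C/C=C(C)/C=C/C=C(C)/C=C/[C@@H]1C(C)=C[C@H](O[Si](c2ccccc2)(c2ccccc2)C(C)(C)C)CC1(C)C
F9 | step 13 | (6S,3'R,6'S)-3'-[(tert-butyldiphenylsilyl)oxy]-ε,ε-caroten-3-one | CC1=CC(=O)CC(C)(C)[C@@H]1/C=C/C(C)=C/C=C/C(C)=C/C=C/C=C(C)/C=C/C=C(C)/C=C/[C@@H]1C(C)=C[C@H](O[Si](c2ccccc2)(c2ccccc2)C(C)(C)C)CC1(C)C
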